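By 15 h the rate of substrate loss in the flask has shrunk, and what that rate has delivered by then caps the target.

all flasks: gas 0.92 mM (held)
- maple: substrate 15 mM; run made earlier
- flask: substrate 10 mM; time 15 h

- maple (time / h: target / %, substrate / %): 0.333: 0, 93.5; 0.833: 0.7, 88.3; 1.50: 0.7, 79.4; 2.50: 1.0, 67.6; 3.00: 3.3, 64.0; 5.00: 7.6, 46.1

(scatter of a reading: 1 percentage point)

- the numbers in the tables scatter by 1 percentage point (one standard deviation)
- at the start none of the gas is in solution
- partner is what gas becomes in solution

- how much target there is at 15 h, in percent of the substrate charged
- concentration of partner in solution at 15 h, in percent of saturation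

Take the rate k[substrate]. From its last reading, the maple run gives k = 0.155 h⁻¹. My reckoning assumes this first order holds at the new charge, and from it you get the substrate half-life, 4.48 h, the time in which the rate of substrate loss falls to half.

In the flask the rate starts at 1.55 mM h⁻¹. Falling [substrate] slows it by that factor each half-life, and 15 h holds 3.35 of them. The rate therefore ends at 0.152 mM h⁻¹, less than at the start.

The accumulated slowing leaves a roof, the reacted share 90.2%, above which target cannot stand if one substrate gives one target. That is the late end. The early end is the maple run at 5.00 h, where 46.3% of the charge is neither substrate nor target, so I expect target to lie below the roof by an unread amount.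

The forecast is a different reckoning: 36% of target and partner at 97% of saturation, holding that “the 10 mM charge should behave the same in percent terms”.

The flask gives target 60.1% and partner 70.3% of saturation.

    substrate → open intermediate (k = 0.160 h⁻¹)
    partner → second intermediate (k = 1.10 h⁻¹)
    open intermediate + second intermediate → target (k = 40.0 M⁻¹ h⁻¹)
    2 second intermediate → homo product (k = 4.10 M⁻¹ h⁻¹)
    gas ⇌ partner, rate k5*(csat - [partner]) (kL = 2.60 h⁻¹)

At 15 h the roof of 90.2% lies close to target 60.1% plus open intermediate 30.9%. The substrate half-life of 4.48 h is shorter than the half-life of 4.8 h of open intermediate by the step to target at that time. Read at 6.0 h, the same flask has a roof of 60.5%. There open intermediate stands at 47.8%, more than substrate or target, and target at 14.0%.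

The data were computed with constants of no real substance, noise included.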